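The cis C2-aryl/C3-methyl pair of the dihydrofuran ring (O1–C2–C3–C3a–C7a) is traced to a cis-β-methyl-γ-aryl-γ-butyrolactone in which C7a is the lactone carbonyl and C3a its α-carbon. One two-enzyme operation reduces the C3=C3a double bond and the C2 ketone of a flat, achiral precursor, an ethyl (E)-aroylcrotonate (aryl ketone, trisubstituted alkene, ester), and closes O1–C7a, setting both centres. The lactone face then steers two enolate alkylations (allyl last, anti to methyl); carbocycle B is closed by Claisen condensation of a saturated ketone chain onto C7a, so no alkene geometry has to be controlled, and C5 is oxidised and O-methylated at the end.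

Key step: step 3

Assumption: benzofuran numbering (O1, C2, C3, C3a, C4–C7, C7a) is used for the target; ring A is the dihydrofuran ring and ring B the carbocycle. Lactones are numbered as furan-2-ones, so lactone C2/C3/C4/C5 become C7a/C3a/C3/C2.
Remark: the target is (2R,3S,3aS), with aryl and methyl cis and allyl anti to methyl. Lactone C5 (R) and C4 (S) map onto C2 and C3, and no structure needed correction.
Remark: ring B is closed from an sp3 chain because a C4=C5 enol ether made by carbonyl olefination would hold C3a trans to the acyl group, from where C7 cannot reach C7a. Compound 4 is used as the pure (E)-isomer, since ene-reductases commonly give opposite C3 configurations from (E)- and (Z)-enoates.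

Step 1
Reactants: 1 1-(3,4,5-trimethoxyphenyl)propan-1-one
Product: 2 1-(3,4,5-trimethoxyphenyl)propane-1,2-dione
Conditions: SeO2 (1.3 equiv), 1,4-dioxane/H2O (20:1), 90 °C
Reagents that add atoms: selenium dioxide, O=[Se]=O
Why: Riley oxidation, in which SeO2 attacks the enol of the aryl ketone and oxidises its only α-methylene group to the 1,2-dione while the arene and its methyl ethers stay untouched; no stereocentre is formed.

Step 2
Reactants: 2 1-(3,4,5-trimethoxyphenyl)propane-1,2-dione, 3 ethyl (triphenylphosphoranylidene)acetate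
Product: 4 ethyl (E)-3-methyl-4-oxo-4-(3,4,5-trimethoxyphenyl)but-2-enoate
Conditions: CH2Cl2, 0 °C → rt; chromatography to remove the minor (Z)-isomer
Reagents that add atoms: none
Why: Wittig olefination with a stabilised ylide, which should add to the acetyl carbonyl (the aroyl carbonyl is deactivated by conjugation with the electron-rich ring and is more hindered) and give mainly the (E)-alkene with the ester trans to the aroyl group.

Step 3
Reactants: 4 ethyl (E)-3-methyl-4-oxo-4-(3,4,5-trimethoxyphenyl)but-2-enoate
Product: 7 (4S,5R)-4-methyl-5-(3,4,5-trimethoxyphenyl)dihydrofuran-2(3H)-one (cis), via saturated keto ester 5 (not isolated), via syn hydroxy ester 6 (not isolated)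
Conditions: ene-reductase (Old Yellow Enzyme family, (S)-selective at C3), NADP+ (cat.), D-glucose (2.5 equiv), glucose dehydrogenase, KH2PO4/K2HPO4 buffer pH 7.0, DMSO (5% v/v), 30 °C; then ketoreductase (NADPH-dependent, (R)-selective at C4), 30 °C; then CF3CO2H (cat.), CH2Cl2, rt
Reagents that add atoms: none
Why: The ene-reductase binds the aryl ketone as the activating group, passes hydride from reduced flavin mononucleotide to C2 of the enoate and a proton from its active-site tyrosine to C3 on the opposite face (net anti addition of H2), so the enzyme pocket, not the flat substrate, fixes the (S)-methyl centre. The ketoreductase then transfers hydride from NADPH to one face of the aryl ketone to give the (4R)-alcohol, again under catalyst control, and the syn γ-hydroxy ester closes to the lactone by 5-exo-trig acyl substitution with loss of ethanol, completed by a trace of acid. The closest known reaction type is the one-pot ene-reductase/alcohol dehydrogenase reduction of γ-oxo enoates to β,γ-disubstituted γ-butyrolactones. The step needs the syn alcohol (cis-lactone), whereas the Felkin–Anh bias of the α-methyl ketone toward small hydride donors favours the anti alcohol, so the selectivity rests on the choice of ketoreductase. It also needs C=C reduction before C=O reduction and survival of the enolisable C3 centre: the ene-reductase is run to completion first at pH 7, and a ketoreductase that accepts only the (S)-ketone turns any slow enolisation into a dynamic kinetic resolution, not a loss of purity.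

Step 4
Reactants: 7 (4S,5R)-4-methyl-5-(3,4,5-trimethoxyphenyl)dihydrofuran-2(3H)-one, 8 2-(2-bromoethyl)-2-methyl-1,3-dioxolane
Product: 9 (3S,4S,5R)-4-methyl-3-[2-(2-methyl-1,3-dioxolan-2-yl)ethyl]-5-(3,4,5-trimethoxyphenyl)dihydrofuran-2(3H)-one
Conditions: LiN(i-Pr)2 (1.1 equiv), THF, −78 °C; then 8 (1.5 equiv), DMPU, Bu4NI (0.1 equiv), −78 → −20 °C
Reagents that add atoms: none
Why: Alkylation of the lithium lactone enolate (SN2, with iodide catalysis to activate the primary bromide), the electrophile entering anti to the neighbouring methyl group to give the 3,4-trans lactone, although this centre is set again in step 5.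

Step 5
Reactants: 9 (3S,4S,5R)-4-methyl-3-[2-(2-methyl-1,3-dioxolan-2-yl)ethyl]-5-(3,4,5-trimethoxyphenyl)dihydrofuran-2(3H)-one, 10 allyl bromide
Product: 12 (3S,4S,5R)-3-allyl-4-methyl-3-(3-oxobutyl)-5-(3,4,5-trimethoxyphenyl)dihydrofuran-2(3H)-one, via ketal lactone 11 (not isolated)
Conditions: LiN(i-Pr)2 (1.2 equiv), THF, −78 °C; then 10 (1.5 equiv), −78 → −30 °C; then 1 M HCl, THF, rt
Reagents that add atoms: water, O
Why: Second enolate alkylation, in which allyl bromide should attack the trisubstituted lactone enolate from the face opposite the cis-disposed methyl and aryl groups and so set the quaternary centre with allyl anti to methyl, followed by acetal hydrolysis of the dioxolane to the methyl ketone in the acidic work-up.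

Step 6
Reactants: 12 (3S,4S,5R)-3-allyl-4-methyl-3-(3-oxobutyl)-5-(3,4,5-trimethoxyphenyl)dihydrofuran-2(3H)-one
Product: 14 (2R,3S,3aS)-3a-allyl-3-methyl-2-(3,4,5-trimethoxyphenyl)-3,3a,4,5-tetrahydrobenzofuran-6(2H)-one, via hydroxy dione 13 (not isolated)
Conditions: LiN(SiMe3)2 (2.2 equiv), THF, −78 → 0 °C; then 1 M HCl; then pyridinium p-toluenesulfonate (5 mol %), CH2Cl2, rt
Reagents that add atoms: none
Why: Intramolecular Claisen (Dieckmann-type) condensation, in which the kinetic methyl-ketone enolate attacks the lactone carbonyl (6-exo-trig) to give the 4,4-disubstituted cyclohexane-1,3-dione as its enolate (δ-keto esters with a quaternary α-carbon are known to close this way), after which the freed benzylic hydroxyl adds to the nearer carbonyl and loses water to give the vinylogous ester; C2, C3 and C3a are not touched.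

Step 7
Reactants: 14 (2R,3S,3aS)-3a-allyl-3-methyl-2-(3,4,5-trimethoxyphenyl)-3,3a,4,5-tetrahydrobenzofuran-6(2H)-one
Product: 15 (2R,3S,3aR,5RS)-3a-allyl-5-hydroxy-3-methyl-2-(3,4,5-trimethoxyphenyl)-3,3a,4,5-tetrahydrobenzofuran-6(2H)-one
Conditions: KN(SiMe3)2 (1.2 equiv), THF, −78 °C; then 2-(phenylsulfonyl)-3-phenyloxaziridine (1.3 equiv), −78 °C; then AcOH
Reagents that add atoms: 2-(phenylsulfonyl)-3-phenyloxaziridine, O=S(=O)(N1OC1c1ccccc1)c1ccccc1
Why: Davis enolate hydroxylation at C5, the only enolisable position of the vinylogous ester (C3a is quaternary, C7 is vinylic); the new carbinol centre should form as a mixture of epimers and is removed in step 8.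

Step 8
Reactants: 15 (2R,3S,3aR,5RS)-3a-allyl-5-hydroxy-3-methyl-2-(3,4,5-trimethoxyphenyl)-3,3a,4,5-tetrahydrobenzofuran-6(2H)-one
Product: 16 (2R,3S,3aS)-3a-allyl-5-hydroxy-3-methyl-2-(3,4,5-trimethoxyphenyl)-3,3a-dihydrobenzofuran-6(2H)-one
Conditions: Dess–Martin periodinane (1.3 equiv), CH2Cl2, 0 °C → rt
Reagents that add atoms: none
Why: Dess–Martin oxidation of the acyloin to the 5,6-dione, which should tautomerise at once toward C4, its only enolisable side, to the conjugated and hydrogen-bonded diosphenol.

Step 9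
Reactants: 16 (2R,3S,3aS)-3a-allyl-5-hydroxy-3-methyl-2-(3,4,5-trimethoxyphenyl)-3,3a-dihydrobenzofuran-6(2H)-one
Product: 17 (2R,3S,3aS)-3a-allyl-5-methoxy-3-methyl-2-(3,4,5-trimethoxyphenyl)-3,3a-dihydrobenzofuran-6(2H)-one (target)
Conditions: MeI (3 equiv), K2CO3 (2 equiv), acetone, rt
Reagents that add atoms: iodomethane, CI
Why: Williamson-type O-methylation of the acidic diosphenol, with O-alkylation favoured because the carbon terminus C4 of the ambident anion is neopentyl; the mild, non-acidic conditions at room temperature should avoid allyl migration and epimerisation at C2.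

Compound list
1 | 1-(3,4,5-trimethoxyphenyl)propan-1-one | CCC(=O)c1cc(OC)c(OC)c(OC)c1 | starting material
2 | 1-(3,4,5-trimethoxyphenyl)propane-1,2-dione | CC(=O)C(=O)c1cc(OC)c(OC)c(OC)c1 | intermediate
3 | ethyl (triphenylphosphoranylidene)acetate | CCOC(=O)C=P(c1ccccc1)(c1ccccc1)c1ccccc1 | starting material
4 | ethyl (E)-3-methyl-4-oxo-4-(3,4,5-trimethoxyphenyl)but-2-enoate | CCOC(=O)/C=C(\C)C(=O)c1cc(OC)c(OC)c(OC)c1 | intermediate
5 | ethyl (S)-3-methyl-4-oxo-4-(3,4,5-trimethoxyphenyl)butanoate | CCOC(=O)C[C@H](C)C(=O)c1cc(OC)c(OC)c(OC)c1 | intermediate (not isolated)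
6 | ethyl (3S,4R)-4-hydroxy-3-methyl-4-(3,4,5-trimethoxyphenyl)butanoate | CCOC(=O)C[C@H](C)[C@@H](O)c1cc(OC)c(OC)c(OC)c1 | intermediate (not isolated)
7 | (4S,5R)-4-methyl-5-(3,4,5-trimethoxyphenyl)dihydrofuran-2(3H)-one (cis) | O=C1O[C@@H](c2cc(OC)c(OC)c(OC)c2)[C@@H](C)C1 | intermediate
8 | 2-(2-bromoethyl)-2-methyl-1,3-dioxolane | CC1(CCBr)OCCO1 | starting material
9 | (3S,4S,5R)-4-methyl-3-[2-(2-methyl-1,3-dioxolan-2-yl)ethyl]-5-(3,4,5-trimethoxyphenyl)dihydrofuran-2(3H)-one | CC1(CC[C@@H]2C(=O)O[C@@H](c3cc(OC)c(OC)c(OC)c3)[C@H]2C)OCCO1 | intermediate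
10 | allyl bromide | C=CCBr | starting material
11 | (3S,4S,5R)-3-allyl-4-methyl-3-[2-(2-methyl-1,3-dioxolan-2-yl)ethyl]-5-(3,4,5-trimethoxyphenyl)dihydrofuran-2(3H)-one | C=CC[C@]1(CCC2(C)OCCO2)C(=O)O[C@@H](c2cc(OC)c(OC)c(OC)c2)[C@H]1C | intermediate (not isolated)
12 | (3S,4S,5R)-3-allyl-4-methyl-3-(3-oxobutyl)-5-(3,4,5-trimethoxyphenyl)dihydrofuran-2(3H)-one | C=CC[C@]1(CCC(C)=O)C(=O)O[C@@H](c2cc(OC)c(OC)c(OC)c2)[C@H]1C | intermediate
13 | (S)-4-allyl-4-[(1R,2S)-1-hydroxy-1-(3,4,5-trimethoxyphenyl)propan-2-yl]cyclohexane-1,3-dione | C=CC[C@@]1(CCC(=O)CC1=O)[C@H](C)[C@@H](O)c1cc(OC)c(OC)c(OC)c1 | intermediate (not isolated)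
14 | (2R,3S,3aS)-3a-allyl-3-methyl-2-(3,4,5-trimethoxyphenyl)-3,3a,4,5-tetrahydrobenzofuran-6(2H)-one | C=CC[C@]12CCC(=O)C=C1O[C@@H](c1cc(OC)c(OC)c(OC)c1)[C@H]2C | intermediate
15 | (2R,3S,3aR,5RS)-3a-allyl-5-hydroxy-3-methyl-2-(3,4,5-trimethoxyphenyl)-3,3a,4,5-tetrahydrobenzofuran-6(2H)-one | C=CC[C@]12CC(O)C(=O)C=C1O[C@@H](c1cc(OC)c(OC)c(OC)c1)[C@H]2C | intermediate
16 | (2R,3S,3aS)-3a-allyl-5-hydroxy-3-methyl-2-(3,4,5-trimethoxyphenyl)-3,3a-dihydrobenzofuran-6(2H)-one | C=CC[C@]12C=C(O)C(=O)C=C1O[C@@H](c1cc(OC)c(OC)c(OC)c1)[C@H]2C | intermediate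
17 | (2R,3S,3aS)-3a-allyl-5-methoxy-3-methyl-2-(3,4,5-trimethoxyphenyl)-3,3a-dihydrobenzofuran-6(2H)-one | C=CC[C@]12C=C(OC)C(=O)C=C1O[C@@H](c1cc(OC)c(OC)c(OC)c1)[C@H]2C | target

Total step count: 9. Longest linear sequence: 9 (steps 1 to 9; compounds 3, 8 and 10 are purchased).

Steps most likely to fail

Step 3. No enzyme pair may give both a high selectivity at C3 and the syn alcohol, or the saturated ketone may enolise before it is reduced. The two reductions would then be separated and run with chemical catalysts. Setting out from 4, asymmetric hydrogenation of the C=C bond ([Rh(cod)2]BF4 with a chiral bisphosphine chosen by screening, H2, MeOH) should give 5, which is now isolated. An oxazaborolidine-catalysed borane reduction (Corey–Bakshi–Shibata, catalyst enantiomer chosen for the 4R alcohol, BH3·SMe2, THF, −20 °C) should override the bias of the α-methyl group and give 6. Treatment with TsOH closes the lactone and the route is rejoined at 7. No compound outside the list is made (F0).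

Step 4. Slow substitution at the unactivated bromide may let loss of HBr from 8 and self-condensation of the lactone enolate take over. The quaternary centre would then be built with a stabilised nucleophile and the side chain by olefination. Setting out from 7, formylation (LiN(i-Pr)2, HCO2Et, THF, −78 °C → rt) should give the hydroxymethylene lactone F1. Its sodium enolate (NaH) would be C-allylated with allyl acetate and Pd(PPh3)4 (zerovalent palladium, Tsuji–Trost, attack anti to the methyl group) to give the aldehyde F2. Horner–Wadsworth–Emmons reaction with dimethyl (2-oxopropyl)phosphonate (LiCl, DBU, MeCN) should give the (E)-enone F3. Conjugate reduction with [(Ph3P)CuH]6 in wet toluene rejoins the route at 12, so steps 4 and 5 are both replaced.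

Step 7. Oxidation of the potassium enolate may be incomplete, or the enolate may add to the sulfonimine formed from the oxidant. C5 would then be oxygenated through an epoxide. Setting out from 14, selenenylation of the enolate (LiN(i-Pr)2, PhSeCl, THF, −78 °C) should give the α-selenide F4. Oxidation with H2O2 and syn elimination of the selenoxide should give the cross-conjugated dienone F5. Nucleophilic epoxidation (t-BuOOH, DBU, CH2Cl2) of the more electrophilic C4=C5 bond should give the epoxy ketone F6. NaOMe in MeOH should open the epoxide at C5 and eliminate water, which rejoins the route at the target 17 and bypasses 15 and 16.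

Further compounds
F0 | step 3 | none | none
F1 | step 4 | (4S,5R)-3-(hydroxymethylene)-4-methyl-5-(3,4,5-trimethoxyphenyl)dihydrofuran-2(3H)-one (enol form of the α-formyl lactone) | O=C1O[C@@H](c2cc(OC)c(OC)c(OC)c2)[C@@H](C)C1=CO
F2 | step 4 | (3S,4S,5R)-3-allyl-4-methyl-2-oxo-5-(3,4,5-trimethoxyphenyl)tetrahydrofuran-3-carbaldehyde | C=CC[C@]1(C=O)C(=O)O[C@@H](c2cc(OC)c(OC)c(OC)c2)[C@H]1C
F3 | step 4 | (3R,4S,5R)-3-allyl-4-methyl-3-[(E)-3-oxobut-1-en-1-yl]-5-(3,4,5-trimethoxyphenyl)dihydrofuran-2(3H)-one | C=CC[C@]1(/C=C/C(C)=O)C(=O)O[C@@H](c2cc(OC)c(OC)c(OC)c2)[C@H]1C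
F4 | step 7 | (2R,3S,3aR,5RS)-3a-allyl-3-methyl-5-(phenylselanyl)-2-(3,4,5-trimethoxyphenyl)-3,3a,4,5-tetrahydrobenzofuran-6(2H)-one | C=CC[C@]12CC([Se]c3ccccc3)C(=O)C=C1O[C@@H](c1cc(OC)c(OC)c(OC)c1)[C@H]2C
F5 | step 7 | (2R,3S,3aR)-3a-allyl-3-methyl-2-(3,4,5-trimethoxyphenyl)-3,3a-dihydrobenzofuran-6(2H)-one | C=CC[C@]12C=CC(=O)C=C1O[C@@H](c1cc(OC)c(OC)c(OC)c1)[C@H]2C
F6 | step 7 | (2R,3S)-3a-allyl-4,5-epoxy-3-methyl-2-(3,4,5-trimethoxyphenyl)-3,3a,4,5-tetrahydrobenzofuran-6(2H)-one (C3a as in 14, epoxide face not assigned) | C=CC[C@]12C3OC3C(=O)C=C1O[C@@H](c1cc(OC)c(OC)c(OC)c1)[C@H]2C
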